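The cyclohexane ring bears a vinyl group on its quaternary carbon C10 and an isopropenyl group on the neighbouring methine C5: a 1,5-diene spanning the C5–C10 ring bond (elemane numbering). The synthesis rests on closing this bond by a metal-templated Cope-type event: 3,3′-reductive elimination of a bis(allyl)palladium joins the two substituted allyl termini, closes the carbocycle, unveils both alkenes and sets the C5/C10 stereocentres at once. The precursor is the cis-disubstituted butanolide of natural (2R,3S)-isocitric acid (C6, C7, C11, C12), carrying an allylboronate arm on C6 and an (E)-allylic carbonate arm on C7; lactone α-methylation, α-hydroxylation and two acylations complete the target.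

Key step: step 9

Remark: atoms are numbered as in elemanolides (C1=C2 vinyl and C14 methyl on C10; C3=C4(C15) isopropenyl on C5; lactone O on C6, C7–C11(C13)–C12(=O); acetate on C8; C9 the ring CH2); monopotassium (2R,3S)-isocitrate is assumed to be purchased, and its lactone has the C6/C7 configuration of the target.

Step 1
Reactants: 1 3-methylbut-2-enal
Product: 2 (E)-tert-butyldimethyl[(3-methylbuta-1,3-dien-1-yl)oxy]silane
Conditions: TBSOTf, Et3N, CH2Cl2, 0 °C
Reagents that add atoms: tert-butyldimethylsilyl trifluoromethanesulfonate, CC(C)(C)[Si](C)(C)OS(=O)(=O)C(F)(F)F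
Why: Soft enolisation of the enal (O-silylation, then γ-deprotonation by Et3N) should give the conjugated silyl dienol ether with the thermodynamically preferred E enol ether geometry.

Step 2
Reactants: 3 monopotassium (2R,3S)-isocitrate
Product: 5 (2R,3S)-isocitric acid lactone anhydride, via isocitric acid lactone 4 (not isolated)
Conditions: 2 M HCl, evaporate, 100 °C; then Ac2O, 70 °C
Reagents that add atoms: none
Why: Acidification and heating close the γ-lactone between the C6 hydroxyl and the C12 carboxyl, and acetic anhydride dehydrates the cis-disposed C5 and C8 carboxyl groups to the cyclic anhydride without touching the two stereocentres that become C6 and C7.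

Step 3
Reactants: 5 (2R,3S)-isocitric acid lactone anhydride
Product: 6 (2R,3S)-2-[(ethylsulfanyl)carbonyl]-5-oxooxolane-3-carboxylic acid
Conditions: EtSH, pyridine, CH2Cl2, −20 °C
Reagents that add atoms: ethanethiol, CCS
Why: Regioselective anhydride thiolysis, in which the thiol should attack the more electrophilic carbonyl C5 on the oxygen-bearing carbon C6 (as in acyloxysuccinic anhydrides), giving the C5 thioester and the C8 acid.

Step 4
Reactants: 6 (2R,3S)-2-[(ethylsulfanyl)carbonyl]-5-oxooxolane-3-carboxylic acid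
Product: 8 S-ethyl (2R,3S)-3-formyl-5-oxooxolane-2-carbothioate, via acid chloride 7 (not isolated)
Conditions: (COCl)2, DMF (cat.), CH2Cl2, 0 °C; then LiAlH(OtBu)3, THF, −78 °C
Reagents that add atoms: none
Why: Acid chloride formation followed by reduction with the hindered hydride LiAlH(OtBu)3 at −78 °C stops at the aldehyde, the thioester and the lactone being much slower to react.

Step 5
Reactants: 8 S-ethyl (2R,3S)-3-formyl-5-oxooxolane-2-carbothioate; 2 (E)-tert-butyldimethyl[(3-methylbuta-1,3-dien-1-yl)oxy]silane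
Product: 9 S-ethyl (2R,3S)-3-[(1S,3E)-1-[(tert-butyldimethylsilyl)oxy]-3-methyl-5-oxopent-3-en-1-yl]-5-oxooxolane-2-carbothioate
Conditions: B(C6F5)3 (10 mol %), CH2Cl2, −78 °C
Reagents that add atoms: none
Why: Vinylogous Mukaiyama aldol addition in which the dienol ether attacks through its γ-carbon to give the (E)-enal, the silyl group is transferred to the aldolate oxygen, and C8 is set by Felkin–Anh approach anti to the larger α-substituent C6 (no chelation with the boron Lewis acid).

Step 6
Reactants: 9 S-ethyl (2R,3S)-3-[(1S,3E)-1-[(tert-butyldimethylsilyl)oxy]-3-methyl-5-oxopent-3-en-1-yl]-5-oxooxolane-2-carbothioate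
Product: 10 (4S,5R)-4-[(1S,3E)-1-[(tert-butyldimethylsilyl)oxy]-3-methyl-5-oxopent-3-en-1-yl]-5-(2-methylprop-2-enoyl)oxolan-2-one
Conditions: CH2=C(CH3)MgBr, ZnBr2, THF, 0 °C; then 9, PdCl2(PPh3)2 (5 mol %), THF–toluene, rt
Reagents that add atoms: isopropenylmagnesium bromide, CC(=C)[Mg]Br
Why: Fukuyama coupling (zerovalent palladium inserts into the C–S bond and the acylpalladium is alkenylated by the organozinc), which tolerates the enal, the lactone and the silyl ether and leaves the α-stereocentre C6 untouched.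

Step 7
Reactants: 10 (4S,5R)-4-[(1S,3E)-1-[(tert-butyldimethylsilyl)oxy]-3-methyl-5-oxopent-3-en-1-yl]-5-(2-methylprop-2-enoyl)oxolan-2-one
Product: 11 (4S,5R)-4-[(1S,3E)-1-[(tert-butyldimethylsilyl)oxy]-5-hydroxy-3-methylpent-3-en-1-yl]-5-(1-hydroxy-2-methylprop-2-en-1-yl)oxolan-2-one (both epimers at the new carbinol C5)
Conditions: NaBH4, CeCl3·7H2O, MeOH, −78 to −40 °C
Reagents that add atoms: none
Why: Luche reduction delivers hydride 1,2 to both the enal and the enone while the lactone is inert; the C5 carbinol forms as a mixture of epimers, which does not matter because C5 becomes an allyl terminus in step 9.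

Step 8
Reactants: 11 (4S,5R)-4-[(1S,3E)-1-[(tert-butyldimethylsilyl)oxy]-5-hydroxy-3-methylpent-3-en-1-yl]-5-(1-hydroxy-2-methylprop-2-en-1-yl)oxolan-2-one
Product: 12 bis(methyl carbonate) of diol 11
Conditions: ClCO2Me, pyridine, DMAP (cat.), CH2Cl2, 0 °C
Reagents that add atoms: methyl chloroformate, COC(Cl)=O
Why: Acylation of the primary and the secondary allylic alcohol with methyl chloroformate gives the two allylic carbonates needed as leaving groups.

Step 9
Reactants: 12 bis(methyl carbonate) of diol 11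
Product: 14 (3aS,4S,6R,7R,7aS)-4-[(tert-butyldimethylsilyl)oxy]-6-ethenyl-6-methyl-7-(prop-1-en-2-yl)hexahydro-1-benzofuran-2(3H)-one, via allylboronate 13 (not isolated)
Conditions: CuCl (5 mol %), Xantphos (5 mol %), KOtBu (10 mol %), B2pin2 (1.05 equiv), THF, 0 °C; then Pd2(dba)3 (2.5 mol %), 1,2-bis(diphenylphosphino)benzene (6 mol %), THF (0.01 M), 60 °C
Reagents that add atoms: none
Why: Copper-catalysed SN2′ borylation should convert only the secondary carbonate, whose 1,1-disubstituted alkene accepts Cu–B addition, into the primary allylboronate 13; zerovalent palladium then ionises the remaining (E)-allylic carbonate, the methoxide set free activates the boronate for transmetalation, and the bis(η1-allyl)palladium collapses by 3,3′-reductive elimination to form the C5–C10 bond. The closest known reactions are the palladium-catalysed allyl–allyl cross-coupling of allylboronates with allylic carbonates, which builds quaternary centres and vicinal stereocentres, and the ring-closing coupling of allylstannanes with allyl acetates to 1,2-dialkenylcycloalkanes. The cyclohexane ring closes between the two substituted allyl termini so that both π-bonds end exocyclic (6-exo with respect to each allyl unit), the eight- and ten-membered alternatives from 1,3′- and 1,1′-coupling being disfavoured by ring size and by the bidentate ligand. C5 is controlled by the C6 stereocentre: allylic 1,3-strain with the C4 methyl keeps H-6 in the alkene plane, so C10 adds to the face that carries the C7 tether and anti to the lactone C6–O bond, which places O-6 equatorial and trans to the isopropenyl group. C10 is controlled by the chair-like seven-membered transition state, fused to the forming ring like a trans-decalin, in which both E-allyl units are equatorial and the C10 methyl is axial, so vinyl ends trans to isopropenyl. The step needs chemoselective mono-borylation, 3,3′-regioselectivity and retention of the E geometry at C10; these are secured by the different alkene substitution of the two carbonates, by the six-membered ring size and by the slow syn–anti exchange at a disubstituted allyl terminus.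

Step 10
Reactants: 14 (3aS,4S,6R,7R,7aS)-4-[(tert-butyldimethylsilyl)oxy]-6-ethenyl-6-methyl-7-(prop-1-en-2-yl)hexahydro-1-benzofuran-2(3H)-one
Product: 15 (3S,3aS,4S,6R,7R,7aS)-4-[(tert-butyldimethylsilyl)oxy]-6-ethenyl-3,6-dimethyl-7-(prop-1-en-2-yl)hexahydro-1-benzofuran-2(3H)-one
Conditions: LiN(iPr)2, THF, −78 °C; MeI, −78 to −40 °C
Reagents that add atoms: iodomethane, CI
Why: Alkylation of the lithium lactone enolate with iodomethane on the convex face of the cis-fused bicycle (anti to C8) introduces C13; the C11 configuration is reset in the next step.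

Step 11
Reactants: 15 (3S,3aS,4S,6R,7R,7aS)-4-[(tert-butyldimethylsilyl)oxy]-6-ethenyl-3,6-dimethyl-7-(prop-1-en-2-yl)hexahydro-1-benzofuran-2(3H)-one
Product: 16 (3S,3aS,4S,6R,7R,7aS)-4-[(tert-butyldimethylsilyl)oxy]-6-ethenyl-3-hydroxy-3,6-dimethyl-7-(prop-1-en-2-yl)hexahydro-1-benzofuran-2(3H)-one
Conditions: KN(SiMe3)2, THF, −78 °C; 2-(phenylsulfonyl)-3-phenyloxaziridine, −78 °C; NH4Cl (aq.)
Reagents that add atoms: 2-(phenylsulfonyl)-3-phenyloxaziridine, O=S(=O)(c1ccccc1)N1OC1c1ccccc1
Why: Enolate hydroxylation with an N-sulfonyloxaziridine, in which the oxidant approaches the tetrasubstituted enolate from the convex face and so places the hydroxyl cis to H-7 and the methyl on the concave face (11S).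

Step 12
Reactants: 16 (3S,3aS,4S,6R,7R,7aS)-4-[(tert-butyldimethylsilyl)oxy]-6-ethenyl-3-hydroxy-3,6-dimethyl-7-(prop-1-en-2-yl)hexahydro-1-benzofuran-2(3H)-one
Product: 17 (3S,3aS,4S,6R,7R,7aS)-4-[(tert-butyldimethylsilyl)oxy]-6-ethenyl-3,6-dimethyl-2-oxo-7-(prop-1-en-2-yl)octahydro-1-benzofuran-3-yl (2Z)-2-methylbut-2-enoate
Conditions: angelic acid, 2,4,6-Cl3C6H2COCl, Et3N, toluene, rt, filter; then 16, LiN(SiMe3)2, THF, −78 to 0 °C
Reagents that add atoms: angelic acid, C/C=C(/C)C(=O)O
Why: Acylation of the lithium alkoxide by the Yamaguchi-type mixed anhydride at its less hindered angeloyl carbonyl, at low temperature and without a nucleophilic amine catalyst, should give the tertiary angelate without Z-to-E isomerisation.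

Step 13
Reactants: 17 (3S,3aS,4S,6R,7R,7aS)-4-[(tert-butyldimethylsilyl)oxy]-6-ethenyl-3,6-dimethyl-2-oxo-7-(prop-1-en-2-yl)octahydro-1-benzofuran-3-yl (2Z)-2-methylbut-2-enoate
Product: 18 (3S,3aR,4S,6R,7R,7aS)-6-ethenyl-4-hydroxy-3,6-dimethyl-2-oxo-7-(prop-1-en-2-yl)octahydro-1-benzofuran-3-yl (2Z)-2-methylbut-2-enoate
Conditions: HF·pyridine, THF, 0 °C to rt
Reagents that add atoms: none
Why: Fluoride-mediated cleavage of the silyl ether; the esters and the lactone are stable and acyl migration is geometrically impossible because O-8 is anti to C11.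

Step 14
Reactants: 18 (3S,3aR,4S,6R,7R,7aS)-6-ethenyl-4-hydroxy-3,6-dimethyl-2-oxo-7-(prop-1-en-2-yl)octahydro-1-benzofuran-3-yl (2Z)-2-methylbut-2-enoate
Product: 19 (3S,3aR,4S,6R,7R,7aS)-4-(acetyloxy)-6-ethenyl-3,6-dimethyl-2-oxo-7-(prop-1-en-2-yl)octahydro-1-benzofuran-3-yl (2Z)-2-methylbut-2-enoate
Conditions: Ac2O, pyridine, DMAP (cat.), CH2Cl2, rt
Reagents that add atoms: acetic anhydride, CC(=O)OC(C)=O
Why: DMAP-catalysed acetylation of the axial secondary alcohol completes the target.

Compound list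
1 | 3-methylbut-2-enal | CC(C)=CC=O | starting material
2 | (E)-tert-butyldimethyl[(3-methylbuta-1,3-dien-1-yl)oxy]silane | CC(=C)/C=C/O[Si](C)(C)C(C)(C)C | intermediate
3 | monopotassium (2R,3S)-isocitrate | [K+].OC(=O)[C@@H](CC(=O)O)[C@@H](O)C(=O)[O-] | starting material
4 | (2R,3S)-5-oxooxolane-2,3-dicarboxylic acid (isocitric acid lactone, carboxyl groups cis) | OC(=O)[C@@H]1[C@@H](OC(=O)C1)C(=O)O | intermediate
5 | (2R,3S)-isocitric acid lactone anhydride (cis-fused cyclic anhydride of 4) | O=C1[C@@H]2[C@@H](OC(=O)C2)C(=O)O1 | intermediate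
6 | (2R,3S)-2-[(ethylsulfanyl)carbonyl]-5-oxooxolane-3-carboxylic acid | OC(=O)[C@@H]1[C@@H](OC(=O)C1)C(=O)SCC | intermediate
7 | S-ethyl (2R,3S)-3-(chlorocarbonyl)-5-oxooxolane-2-carbothioate | ClC(=O)[C@@H]1[C@@H](OC(=O)C1)C(=O)SCC | intermediate
8 | S-ethyl (2R,3S)-3-formyl-5-oxooxolane-2-carbothioate | O=C[C@@H]1[C@@H](OC(=O)C1)C(=O)SCC | intermediate
9 | S-ethyl (2R,3S)-3-[(1S,3E)-1-[(tert-butyldimethylsilyl)oxy]-3-methyl-5-oxopent-3-en-1-yl]-5-oxooxolane-2-carbothioate | O=C/C=C(\C)C[C@H](O[Si](C)(C)C(C)(C)C)[C@@H]1[C@@H](OC(=O)C1)C(=O)SCC | intermediate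
10 | (4S,5R)-4-[(1S,3E)-1-[(tert-butyldimethylsilyl)oxy]-3-methyl-5-oxopent-3-en-1-yl]-5-(2-methylprop-2-enoyl)oxolan-2-one | O=C/C=C(\C)C[C@H](O[Si](C)(C)C(C)(C)C)[C@@H]1[C@@H](OC(=O)C1)C(=O)C(C)=C | intermediate
11 | (4S,5R)-4-[(1S,3E)-1-[(tert-butyldimethylsilyl)oxy]-5-hydroxy-3-methylpent-3-en-1-yl]-5-(1-hydroxy-2-methylprop-2-en-1-yl)oxolan-2-one (both carbinol epimers) | OC/C=C(\C)C[C@H](O[Si](C)(C)C(C)(C)C)[C@@H]1[C@@H](OC(=O)C1)C(O)C(C)=C | intermediate
12 | (4S,5R)-4-[(1S,3E)-1-[(tert-butyldimethylsilyl)oxy]-5-[(methoxycarbonyl)oxy]-3-methylpent-3-en-1-yl]-5-{1-[(methoxycarbonyl)oxy]-2-methylprop-2-en-1-yl}oxolan-2-one | COC(=O)OC/C=C(\C)C[C@H](O[Si](C)(C)C(C)(C)C)[C@@H]1[C@@H](OC(=O)C1)C(OC(=O)OC)C(C)=C | intermediate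
13 | (4S,5S)-4-[(1S,3E)-1-[(tert-butyldimethylsilyl)oxy]-5-[(methoxycarbonyl)oxy]-3-methylpent-3-en-1-yl]-5-[(1E)-2-methyl-3-(4,4,5,5-tetramethyl-1,3,2-dioxaborolan-2-yl)prop-1-en-1-yl]oxolan-2-one | COC(=O)OC/C=C(\C)C[C@H](O[Si](C)(C)C(C)(C)C)[C@@H]1[C@@H](OC(=O)C1)/C=C(\C)CB2OC(C)(C)C(C)(C)O2 | intermediate
14 | (3aS,4S,6R,7R,7aS)-4-[(tert-butyldimethylsilyl)oxy]-6-ethenyl-6-methyl-7-(prop-1-en-2-yl)hexahydro-1-benzofuran-2(3H)-one | C=C[C@@]1(C)C[C@H](O[Si](C)(C)C(C)(C)C)[C@@H]2[C@@H](OC(=O)C2)[C@@H]1C(=C)C | intermediate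
15 | (3S,3aS,4S,6R,7R,7aS)-4-[(tert-butyldimethylsilyl)oxy]-6-ethenyl-3,6-dimethyl-7-(prop-1-en-2-yl)hexahydro-1-benzofuran-2(3H)-one | C=C[C@@]1(C)C[C@H](O[Si](C)(C)C(C)(C)C)[C@@H]2[C@@H](OC(=O)[C@H]2C)[C@@H]1C(=C)C | intermediate
16 | (3S,3aS,4S,6R,7R,7aS)-4-[(tert-butyldimethylsilyl)oxy]-6-ethenyl-3-hydroxy-3,6-dimethyl-7-(prop-1-en-2-yl)hexahydro-1-benzofuran-2(3H)-one | C=C[C@@]1(C)C[C@H](O[Si](C)(C)C(C)(C)C)[C@@H]2[C@@H](OC(=O)[C@@]2(C)O)[C@@H]1C(=C)C | intermediate
17 | (3S,3aS,4S,6R,7R,7aS)-4-[(tert-butyldimethylsilyl)oxy]-6-ethenyl-3,6-dimethyl-2-oxo-7-(prop-1-en-2-yl)octahydro-1-benzofuran-3-yl (2Z)-2-methylbut-2-enoate | C=C[C@@]1(C)C[C@H](O[Si](C)(C)C(C)(C)C)[C@@H]2[C@@H](OC(=O)[C@@]2(C)OC(=O)/C(C)=C\C)[C@@H]1C(=C)C | intermediate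
18 | (3S,3aR,4S,6R,7R,7aS)-6-ethenyl-4-hydroxy-3,6-dimethyl-2-oxo-7-(prop-1-en-2-yl)octahydro-1-benzofuran-3-yl (2Z)-2-methylbut-2-enoate | C=C[C@@]1(C)C[C@H](O)[C@@H]2[C@@H](OC(=O)[C@@]2(C)OC(=O)/C(C)=C\C)[C@@H]1C(=C)C | intermediate
19 | (3S,3aR,4S,6R,7R,7aS)-4-(acetyloxy)-6-ethenyl-3,6-dimethyl-2-oxo-7-(prop-1-en-2-yl)octahydro-1-benzofuran-3-yl (2Z)-2-methylbut-2-enoate (CNP0140071.1) | C=C[C@@]1(C)C[C@H](OC(C)=O)[C@@H]2[C@@H](OC(=O)[C@@]2(C)OC(=O)/C(C)=C\C)[C@@H]1C(=C)C | target

Total step count: 14. Longest linear sequence: 13 steps (steps 2 to 14, from 3); step 1 prepares reagent 2.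

Steps most likely to fail

Step 9. The borylation may run on both carbonates or the boronate may be protodeboronated, the E geometry at C10 may erode by syn–anti exchange, the chair and boat transition states may not be discriminated well enough (poor facial selectivity at C10), or the allylpalladium may eliminate to a diene. The fallback makes the same bond with stoichiometric zerovalent nickel. Diol 11 is treated with PBr3 (Et2O, −20 °C; the secondary allylic alcohol reacts with allylic transposition) to give the dibromide (4S,5S)-5-[(1E)-3-bromo-2-methylprop-1-en-1-yl]-4-[(1S,3E)-5-bromo-1-[(tert-butyldimethylsilyl)oxy]-3-methylpent-3-en-1-yl]oxolan-2-one F1. Slow addition of F1 to Ni(cod)2 in DMF at room temperature should couple the two allylnickel units at their substituted termini, the classical reductive closure of 1,10-dibromodeca-2,8-dienes to 1,2-dialkenylcyclohexanes, and return lactone 14. The fallback sets out from 11 and comes back at 14.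

Step 5. Facial selectivity at the aldehyde may be poor, and the β-acyloxy aldehyde may epimerise at C7 or lose the lactone carboxylate by β-elimination under the Lewis acid. The fallback sets C8 by reagent control. Aldehyde 8 is treated with the enantiomer of B-methallyldiisopinocampheylborane that delivers the 8S carbinol (Et2O, −78 °C) to give S-ethyl (2R,3R)-3-[(1S)-1-hydroxy-3-methylbut-3-en-1-yl]-5-oxooxolane-2-carbothioate F2. F2 is silylated at once (TBSOTf, 2,6-lutidine, CH2Cl2, −78 °C) to S-ethyl (2R,3S)-3-[(1S)-1-[(tert-butyldimethylsilyl)oxy]-3-methylbut-3-en-1-yl]-5-oxooxolane-2-carbothioate F3. Cross-metathesis of F3 with crotonaldehyde (second-generation Hoveyda–Grubbs catalyst, CH2Cl2, 40 °C) should install the (E)-enal. The fallback sets out from 8 and comes back at 9.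

Step 12. The hindered tertiary alkoxide may resist acylation, and forcing conditions may isomerise the angelate to the tiglate. The fallback builds the Z-alkene on the ester instead. Alcohol 16 is acylated with 2-[bis(2,2,2-trifluoroethoxy)phosphoryl]propanoyl chloride (Et3N, CH2Cl2, 0 °C; acylation through the reactive phosphono-ketene) to give (3S,3aS,4S,6R,7R,7aS)-4-[(tert-butyldimethylsilyl)oxy]-6-ethenyl-3,6-dimethyl-2-oxo-7-(prop-1-en-2-yl)octahydro-1-benzofuran-3-yl 2-[bis(2,2,2-trifluoroethoxy)phosphoryl]propanoate F4. Still–Gennari olefination of F4 with acetaldehyde (KN(SiMe3)2, 18-crown-6, THF, −78 °C) should give the Z-configured ester. The fallback sets out from 16 and comes back at 17.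

Further compounds
F1 | step 9 | (4S,5S)-5-[(1E)-3-bromo-2-methylprop-1-en-1-yl]-4-[(1S,3E)-5-bromo-1-[(tert-butyldimethylsilyl)oxy]-3-methylpent-3-en-1-yl]oxolan-2-one | BrC/C=C(\C)C[C@H](O[Si](C)(C)C(C)(C)C)[C@@H]1[C@@H](OC(=O)C1)/C=C(\C)CBr
F2 | step 5 | S-ethyl (2R,3R)-3-[(1S)-1-hydroxy-3-methylbut-3-en-1-yl]-5-oxooxolane-2-carbothioate | CC(=C)C[C@H](O)[C@@H]1[C@@H](OC(=O)C1)C(=O)SCC
F3 | step 5 | S-ethyl (2R,3S)-3-[(1S)-1-[(tert-butyldimethylsilyl)oxy]-3-methylbut-3-en-1-yl]-5-oxooxolane-2-carbothioate | CC(=C)C[C@H](O[Si](C)(C)C(C)(C)C)[C@@H]1[C@@H](OC(=O)C1)C(=O)SCC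
F4 | step 12 | (3S,3aS,4S,6R,7R,7aS)-4-[(tert-butyldimethylsilyl)oxy]-6-ethenyl-3,6-dimethyl-2-oxo-7-(prop-1-en-2-yl)octahydro-1-benzofuran-3-yl 2-[bis(2,2,2-trifluoroethoxy)phosphoryl]propanoate | C=C[C@@]1(C)C[C@H](O[Si](C)(C)C(C)(C)C)[C@@H]2[C@@H](OC(=O)[C@@]2(C)OC(=O)C(C)P(=O)(OCC(F)(F)F)OCC(F)(F)F)[C@@H]1C(=C)C
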